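## Analysis of the target

Target 24 is a depsidone: two benzene rings (ring A and ring B) are joined by a seven-membered ring C that holds a diaryl ether oxygen and an aryl ester (lactone), and ring B is fused to a 2,2-dimethyl-2,3-dihydropyran-4-one (ring D). With the tricyclic core numbered as a dibenzo[b,e][1,4]dioxepin-11-one, ring A carries C1 (CH3), C2 (H), C3 (OH), C4 (CHO), C4a (bound to the ether oxygen O5) and C11a (bound to the lactone carbonyl C11), and ring B carries C5a (O5), C6 (OH), C7 (ring D oxygen), C8 (ring D carbonyl), C9 (CH3) and C9a (lactone oxygen O10). There is no stereocentre, so no configuration has to be set; the only chiral species on the way is a transient racemic cycloadduct. The sensitive groups are the aryl ester of ring C (opened by organometallic reagents and alkoxides), the aldehyde ortho to a phenol, the electron-rich free phenols, and the β-aryloxy ketone of ring D, whose tertiary alkyl aryl ether can open by retro-oxa-Michael reaction. The difficulty is the substitution density: ring A is pentasubstituted, ring B hexasubstituted, and O5 joins two carbons that each have two ortho substituents. In addition, the two oxygens ortho to C5a (on C6 and C9a) must be told apart so that the lactone closes to C9a only, and the formyl group must sit at C4 and not at C2. The strategy rests on C4a and C11a being neighbours: they map onto the two sp carbons of an aryloxypropiolate, and C4, C3, C2 and C1 map onto C3 to C6 of a 3-bromo-4-methoxy-6-methyl-2-pyrone, so that O5 is bound to carbon before ring A exists.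

## Retrosynthetic reasoning

**Ring D.** The C8–acyl bond and the bond from the C7 oxygen to C(CH3)2 are cut, leading to triol 21 and 3,3-dimethylacrylic acid 22. C8 is the only unsubstituted carbon of ring B, so the acylation has one site there, and the five-carbon unit arrives at the ketone oxidation state. The ring is made last because its β-aryloxy ketone would not survive the organolithium steps. The forward reaction must acylate C8 (enone 23) and let the C7 hydroxyl add to the enone.

**Methyl ethers.** The three O–CH3 bonds of 21 are restored, giving 20. Methyl ethers are the phenol masks that tolerate organolithium reagents and the hot cycloaddition. They come off only after ring C is closed, so that the C6 oxygen stays blocked during lactonisation.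

**Ring C.** The C11–O10 bond of 20 is cut, giving hydroxy acid 19. This bond is chosen over the two bonds to O5 because it is an acyl transfer between groups already held side by side by the diaryl ether, whereas a bond to O5 would mean substitution at a carbon with two ortho substituents. The forward step must activate a hindered benzoic acid; 19 comes from 18 by removing the one acetal protecting group, which frees the C9a hydroxyl only.

**Formyl group.** The C4–CHO bond of 18 is cut, giving aryllithium 17 and bromide 16. The bromine is a position marker placed before ring A exists, so no regiochemical question arises on the arene. The exchange is run on the carboxylic acid 16 (from ester 15), whose lithium salt protects the carboxyl carbon, and it comes before lactonisation because the aryl ester of ring C would not tolerate an aryllithium.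

**Ring A.** The C4–C4a and C1–C11a bonds of 15 are cut, giving propiolate 11 and bromopyrone 13 by way of the bridged adduct 14. All five substituents of ring A and the diaryl ether oxygen are in place when the ring forms. The forward reaction must add the alkyne across C3 and C6 of the pyrone in one orientation and then aromatise by decarboxylation.

**Propiolate.** The bond between the alkyne and the ester carbon of 11 is cut, giving acetylide 10. This is traced through chloroalkyne 9 to the dichlorovinyl ether 8, in which O5 is already bound to the two future ring A carbons.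

**Ring B.** Ether 8 is taken back through phenol 7 and formate 6 to aldehyde 5, and 5 to phenol 3 and trichloroethylene 4. The aldehyde carbon of 3 is exchanged for the C9a oxygen by Baeyer–Villiger oxidation. The dichlorovinyl ether is put on first, so that it also protects the O5 oxygen during that oxidation. Phenol 3 comes from 2 by chelation-controlled cleavage of the one methoxy group ortho to the formyl group, and 2 from 3,4,5-trimethoxytoluene 1 by formylation.

**Pyrone.** The C3–Br bond of 13 is cut, giving 4-methoxy-6-methyl-2-pyrone 12; C3 is its most nucleophilic carbon.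

## Alternatives that were turned down

**Alternative 1: the lactone carbonyl from carbon monoxide.** Both bonds to C11 are cut (C11a–C11 and C11–O10), which leads to the iodo diaryl ether A1, carrying ring D, the formyl group and a free C9a hydroxyl, and to carbon monoxide A2. In the forward step Pd(OAc)2 with a wide-bite-angle bisphosphine and an amine base would insert into the C–I bond, take up A2, and the aroylpalladium species would be captured by the C9a phenol, closing ring C to A3, the C6 methyl ether of 24. On one point this plan is stronger: no carboxyl group is carried, so nothing like the hindered ester hydrolysis and acid activation of steps 9 and 12 is needed, and ring C closes very late. Against it, A1 already contains the diaryl ether with four ortho substituents, which would have to be made by Ullmann or SNAr coupling of two fully substituted arenes; that is the hardest bond of the molecule. Oxidative addition at an iodide flanked by a methyl and an aryloxy group is also slow, and A3 still needs demethylation at C6 next to the acid-sensitive ring D. The chosen route spends two extra steps on the carboxyl group but attaches O5 to an sp carbon, where crowding does not matter.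

**Alternative 2: ring D from an ortho-quinone methide.** The benzylic C–C bond and the O–C(CH3)2 bond of the pyran are cut. Heating the Mannich base A4 in the presence of isobutene A5 would expel its amine and give the ortho-quinone methide A6, which adds A5 in a hetero-(4+2) reaction to give chroman A7. Its oxygen and C4a correspond to the C7 oxygen and C8 of 24, and its bromine marks the site of O5. This is stronger than the chosen route on ring D: the cycloaddition is regiospecific, sets the quaternary carbon on a simple arene, and avoids the late Friedel–Crafts annulation of step 14. Against it, A7 is a chroman and not a chromanone, so its benzylic CH2 must later be oxidised in a molecule with two aryl methyl groups. The key step also leaves ring A, ring C and the crowded diaryl ether unsolved; the ether would again have to be made from the hindered bromide A7. The chosen route forms ring D in one step at the ketone oxidation state and puts its main risk into the bond-forming event that solves the diaryl ether.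

**Alternative 3: intramolecular cycloaddition closing rings A and C together.** The C4a–C11a and C1–C2 bonds are cut. The precursor A8 is a ring B catechol with a but-2-ynoate ester on one oxygen and a 2-bromo-3-silyloxydienyl ether on the other; heating would give the racemic cyclohexa-1,4-diene A9 fused to the lactone. It is stronger on two points: the cycloaddition is intramolecular and should need less heat than the bimolecular step 8, and it closes two rings at once. Against it, A8 joins a labile aryl alkynoate to an acid-sensitive silyl dienol ether, and an aryl 2-bromodienyl ether has no general preparation. A9 must then be dehydrogenated to the arene. Above all, the bromine would have to be turned into the aldehyde after the lactone exists, where aryllithium or arylmagnesium chemistry is excluded. The chosen route accepts a bimolecular cycloaddition but delivers an aromatic ring A directly and formylates before ring C is closed.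

Key step: step 8

Remarks: 4-methoxy-6-methyl-2-pyrone 12 is assumed to be purchasable. Dichloroacetylene is formed only in situ in step 3 and is never isolated. All compounds are achiral except the transient racemic adduct 14.

## Route

**Step 1**
Reactants: 1 3,4,5-trimethoxytoluene
Product: 2 2,3,4-trimethoxy-6-methylbenzaldehyde
Conditions: POCl3, DMF, 0 °C → 80 °C; then aq. NaOAc
Reagents that add atoms: N,N-dimethylformamide, CN(C)C=O; water, O
Why: Vilsmeier–Haack formylation; the two free positions of 1 are equivalent and each is ortho and para to a methoxy group, so a single aldehyde should form.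

**Step 2**
Reactants: 2 2,3,4-trimethoxy-6-methylbenzaldehyde
Product: 3 2-hydroxy-3,4-dimethoxy-6-methylbenzaldehyde
Conditions: BCl3 (1.2 equiv), CH2Cl2, −78 °C → 0 °C; then H2O
Reagents that add atoms: none
Why: Chelation-controlled demethylation: BCl3 bound to the formyl oxygen cleaves only the methoxy group ortho to it, which frees the oxygen that becomes O5.

**Step 3**
Reactants: 3 2-hydroxy-3,4-dimethoxy-6-methylbenzaldehyde; 4 trichloroethylene
Product: 5 2-{[(E)-1,2-dichloroethenyl]oxy}-3,4-dimethoxy-6-methylbenzaldehyde
Conditions: K2CO3, DMF, 70 °C
Reagents that add atoms: none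
Why: O-Vinylation of a phenol with trichloroethylene: base eliminates HCl from 4 to dichloroacetylene and the phenoxide adds in anti fashion to give the (E)-dichlorovinyl ether; the aldehyde has no α-hydrogen and should be inert.

**Step 4**
Reactants: 5 2-{[(E)-1,2-dichloroethenyl]oxy}-3,4-dimethoxy-6-methylbenzaldehyde
Product: 7 2-{[(E)-1,2-dichloroethenyl]oxy}-3,4-dimethoxy-6-methylphenol, via aryl formate 6 (not isolated)
Conditions: mCPBA, NaHCO3, CH2Cl2, 0 °C → rt; then K2CO3, MeOH, 0 °C
Reagents that add atoms: 3-chloroperbenzoic acid, O=C(OO)c1cccc(Cl)c1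
Why: Baeyer–Villiger oxidation in which the aryl group, electron-rich through its ortho and para oxygens, migrates in preference to hydrogen; formate 6 is then methanolysed. The doubly chlorinated enol ether should be too electron-poor for epoxidation, so it also protects the O5 oxygen.

**Step 5**
Reactants: 7 2-{[(E)-1,2-dichloroethenyl]oxy}-3,4-dimethoxy-6-methylphenol
Product: 8 2-{[(E)-1,2-dichloroethenyl]oxy}-3,4-dimethoxy-1-(methoxymethoxy)-6-methylbenzene
Conditions: MOMCl, iPr2NEt, CH2Cl2, 0 °C → rt
Reagents that add atoms: chloromethyl methyl ether, COCCl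
Why: O-Alkylation of the phenol to the methoxymethyl acetal; this group marks the future O10 oxygen and distinguishes it from the methyl ether on the other side of O5.

**Step 6**
Reactants: 8 2-{[(E)-1,2-dichloroethenyl]oxy}-3,4-dimethoxy-1-(methoxymethoxy)-6-methylbenzene
Product: 11 methyl 3-[2,3-dimethoxy-6-(methoxymethoxy)-5-methylphenoxy]prop-2-ynoate, via chloroethynyl aryl ether 9 (not isolated), via lithium aryloxyacetylide 10 (not isolated)
Conditions: n-BuLi (2.3 equiv), THF, −78 °C → −40 °C; then inverse addition to ClCO2Me, THF, −78 °C → 0 °C
Reagents that add atoms: methyl chloroformate, COC(=O)Cl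
Why: Ynol ether synthesis from a dichlorovinyl ether: the first equivalent of n-BuLi eliminates HCl to chloroalkyne 9, the second effects chlorine–lithium exchange to acetylide 10, which is C-acylated by the chloroformate. Inverse addition at low temperature should prevent a second addition to the new ester.

**Step 7**
Reactants: 12 4-methoxy-6-methyl-2H-pyran-2-one
Product: 13 3-bromo-4-methoxy-6-methyl-2H-pyran-2-one
Conditions: NBS, MeCN, rt
Reagents that add atoms: N-bromosuccinimide, O=C1CCC(=O)N1Br
Why: Electrophilic bromination at C3, the α-carbon of the vinylogous carbonate and the most nucleophilic position of the pyrone.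

**Step 8**
Reactants: 11 methyl 3-[2,3-dimethoxy-6-(methoxymethoxy)-5-methylphenoxy]prop-2-ynoate; 13 3-bromo-4-methoxy-6-methyl-2H-pyran-2-one
Product: 15 methyl 3-bromo-2-[2,3-dimethoxy-6-(methoxymethoxy)-5-methylphenoxy]-4-methoxy-6-methylbenzoate, via bridged bicyclic lactone 14 (not isolated)
Conditions: 13 (2 equiv), degassed toluene, BHT (cat.), sealed tube, 160 °C
Reagents that add atoms: none
Why: The pyrone acts as a diene across C3 and C6 and adds the alkyne in a thermal (4+2) cycloaddition to the racemic 2-oxabicyclo[2.2.2]octadienone 14, which loses carbon dioxide in a retro-(4+2) step to give benzoate 15 irreversibly. The closest known reaction type is the Diels–Alder/decarboxylation of 4-alkoxy- and 3-bromo-2-pyrones with alkynoates to give benzoates. Ring A closes by intermolecular cycloaddition: the C4–C4a and C1–C11a bonds form in one concerted, asynchronous event, with no separate cyclisation step. The two bridgehead centres of 14 are fixed relative to each other by the bridge and vanish on aromatisation, so no stereocentre needs control. The selectivity needed is regiochemical. Pyrone C3, the β-carbon of the enol ether and the nucleophilic diene terminus, should bond to the aryloxy-bearing alkyne carbon, which is the electrophilic β-carbon of the ynoate. Pyrone C6, the electrophilic terminus, should bond to the ester-bearing carbon, which is the nucleophilic carbon of the ynol ether; both polarisations favour the same orientation and place the ester para to the methoxy group. Excess pyrone offsets the slow bimolecular rate, and the product arene cannot react further.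

**Step 9**
Reactants: 15 methyl 3-bromo-2-[2,3-dimethoxy-6-(methoxymethoxy)-5-methylphenoxy]-4-methoxy-6-methylbenzoate
Product: 16 3-bromo-2-[2,3-dimethoxy-6-(methoxymethoxy)-5-methylphenoxy]-4-methoxy-6-methylbenzoic acid
Conditions: KOH, DMSO/H2O, 90 °C; then 1 M HCl to pH 3, 0 °C
Reagents that add atoms: potassium hydroxide, [K+].[OH-]
Why: Saponification of a di-ortho-substituted methyl benzoate with hydroxide in aqueous DMSO; the bromide, the acetal and the diaryl ether are stable to base, and the free carboxyl group is what steps 10 and 12 need.

**Step 10**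
Reactants: 16 3-bromo-2-[2,3-dimethoxy-6-(methoxymethoxy)-5-methylphenoxy]-4-methoxy-6-methylbenzoic acid
Product: 18 2-[2,3-dimethoxy-6-(methoxymethoxy)-5-methylphenoxy]-3-formyl-4-methoxy-6-methylbenzoic acid, via dilithiated carboxylate 17 (not isolated)
Conditions: n-BuLi (2.2 equiv), THF, −78 °C; then DMF, −78 °C → 0 °C; aq. NH4Cl, then pH 3
Reagents that add atoms: N,N-dimethylformamide, CN(C)C=O
Why: The first equivalent of n-BuLi forms the lithium carboxylate, which resists further attack, and the second effects bromine–lithium exchange at the carbon flanked by two oxygens to give 17. Formylation with DMF (Bouveault reaction) then places the aldehyde exactly where the bromine stood.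

**Step 11**
Reactants: 18 2-[2,3-dimethoxy-6-(methoxymethoxy)-5-methylphenoxy]-3-formyl-4-methoxy-6-methylbenzoic acid
Product: 19 3-formyl-2-(6-hydroxy-2,3-dimethoxy-5-methylphenoxy)-4-methoxy-6-methylbenzoic acid
Conditions: 3 M HCl, THF, 50 °C
Reagents that add atoms: none
Why: Acid hydrolysis of the methoxymethyl acetal; the three aryl methyl ethers remain, so only the C9a hydroxyl is freed and lactonisation cannot take place at the C6 oxygen.

**Step 12**
Reactants: 19 3-formyl-2-(6-hydroxy-2,3-dimethoxy-5-methylphenoxy)-4-methoxy-6-methylbenzoic acid
Product: 20 3,6,7-trimethoxy-1,9-dimethyl-11-oxo-11H-dibenzo[b,e][1,4]dioxepine-4-carbaldehyde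
Conditions: (CF3CO)2O, toluene, 0 °C → rt, high dilution
Reagents that add atoms: none
Why: Lactonisation through the mixed trifluoroacetic anhydride, the classical way to esterify hindered, electron-rich benzoic acids with phenols. The diaryl ether holds the phenol next to the activated carboxyl group, so the seven-membered ring should close in preference to intermolecular acylation.

**Step 13**
Reactants: 20 3,6,7-trimethoxy-1,9-dimethyl-11-oxo-11H-dibenzo[b,e][1,4]dioxepine-4-carbaldehyde
Product: 21 3,6,7-trihydroxy-1,9-dimethyl-11-oxo-11H-dibenzo[b,e][1,4]dioxepine-4-carbaldehyde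
Conditions: BBr3 (6 equiv), CH2Cl2, −78 °C → 0 °C; then ice water
Reagents that add atoms: none
Why: Lewis-acid demethylation of all three aryl methyl ethers (bromide attacks the O-methyl groups of the boron complexes by SN2); the aryl ester has no alkyl–oxygen bond to cleave, and the aldehyde is recovered on hydrolysis.

**Step 14**
Reactants: 21 3,6,7-trihydroxy-1,9-dimethyl-11-oxo-11H-dibenzo[b,e][1,4]dioxepine-4-carbaldehyde; 22 3,3-dimethylacrylic acid
Product: 24 target CNP0271978.0 (the 3,6-dihydroxy-1,9-dimethyl-4-formyl depsidone bearing a 2,2-dimethyl-2,3-dihydropyran-4-one fused at C7 through oxygen and at C8 through the carbonyl), via aryl prenyl ketone 23 (not isolated)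
Conditions: P2O5/MeSO3H (Eaton's reagent), 70 °C
Reagents that add atoms: none
Why: Friedel–Crafts acylation by the activated acid at C8, the only free position of ring B (ortho to the C7 hydroxyl, para to O5), gives enone 23, whose C7 hydroxyl adds to the β-carbon (oxa-Michael, 6-endo-trig) to close ring D, as known for 2,2-dimethylchroman-4-ones from phenols. Ring A should not compete, because its two oxygen donors are conjugated with the formyl and lactone carbonyl groups.

## Compound list

1 | 3,4,5-trimethoxytoluene | COc1cc(C)cc(OC)c1OC | starting material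
2 | 2,3,4-trimethoxy-6-methylbenzaldehyde | Cc1cc(OC)c(OC)c(OC)c1C=O | intermediate
3 | 2-hydroxy-3,4-dimethoxy-6-methylbenzaldehyde | Cc1cc(OC)c(OC)c(O)c1C=O | intermediate
4 | trichloroethylene | ClC=C(Cl)Cl | starting material
5 | 2-{[(E)-1,2-dichloroethenyl]oxy}-3,4-dimethoxy-6-methylbenzaldehyde | Cc1cc(OC)c(OC)c(O/C(Cl)=C\Cl)c1C=O | intermediate
6 | 2-{[(E)-1,2-dichloroethenyl]oxy}-3,4-dimethoxy-6-methylphenyl formate (not isolated) | Cc1cc(OC)c(OC)c(O/C(Cl)=C\Cl)c1OC=O | intermediate
7 | 2-{[(E)-1,2-dichloroethenyl]oxy}-3,4-dimethoxy-6-methylphenol | Cc1cc(OC)c(OC)c(O/C(Cl)=C\Cl)c1O | intermediate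
8 | 2-{[(E)-1,2-dichloroethenyl]oxy}-3,4-dimethoxy-1-(methoxymethoxy)-6-methylbenzene | Cc1cc(OC)c(OC)c(O/C(Cl)=C\Cl)c1OCOC | intermediate
9 | 2-(chloroethynyloxy)-3,4-dimethoxy-1-(methoxymethoxy)-6-methylbenzene (not isolated) | Cc1cc(OC)c(OC)c(OC#CCl)c1OCOC | intermediate
10 | lithium [2,3-dimethoxy-6-(methoxymethoxy)-5-methylphenoxy]acetylide (not isolated) | Cc1cc(OC)c(OC)c(OC#C[Li])c1OCOC | intermediate
11 | methyl 3-[2,3-dimethoxy-6-(methoxymethoxy)-5-methylphenoxy]prop-2-ynoate | COC(=O)C#COc1c(OC)c(OC)cc(C)c1OCOC | intermediate
12 | 4-methoxy-6-methyl-2H-pyran-2-one | COC1=CC(=O)OC(C)=C1 | starting material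
13 | 3-bromo-4-methoxy-6-methyl-2H-pyran-2-one | COC1=C(Br)C(=O)OC(C)=C1 | intermediate
14 | methyl 4-bromo-5-[2,3-dimethoxy-6-(methoxymethoxy)-5-methylphenoxy]-8-methoxy-1-methyl-3-oxo-2-oxabicyclo[2.2.2]octa-5,7-diene-6-carboxylate (racemic, one enantiomer drawn, not isolated) | C[C@]12OC(=O)[C@](Br)(C(OC)=C1)C(Oc3c(OC)c(OC)cc(C)c3OCOC)=C2C(=O)OC | intermediate
15 | methyl 3-bromo-2-[2,3-dimethoxy-6-(methoxymethoxy)-5-methylphenoxy]-4-methoxy-6-methylbenzoate | COC(=O)c1c(C)cc(OC)c(Br)c1Oc1c(OC)c(OC)cc(C)c1OCOC | intermediate
16 | 3-bromo-2-[2,3-dimethoxy-6-(methoxymethoxy)-5-methylphenoxy]-4-methoxy-6-methylbenzoic acid | OC(=O)c1c(C)cc(OC)c(Br)c1Oc1c(OC)c(OC)cc(C)c1OCOC | intermediate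
17 | lithium 2-[2,3-dimethoxy-6-(methoxymethoxy)-5-methylphenoxy]-3-lithio-4-methoxy-6-methylbenzoate (not isolated) | [Li]OC(=O)c1c(C)cc(OC)c([Li])c1Oc1c(OC)c(OC)cc(C)c1OCOC | intermediate
18 | 2-[2,3-dimethoxy-6-(methoxymethoxy)-5-methylphenoxy]-3-formyl-4-methoxy-6-methylbenzoic acid | OC(=O)c1c(C)cc(OC)c(C=O)c1Oc1c(OC)c(OC)cc(C)c1OCOC | intermediate
19 | 3-formyl-2-(6-hydroxy-2,3-dimethoxy-5-methylphenoxy)-4-methoxy-6-methylbenzoic acid | OC(=O)c1c(C)cc(OC)c(C=O)c1Oc1c(OC)c(OC)cc(C)c1O | intermediate
20 | 3,6,7-trimethoxy-1,9-dimethyl-11-oxo-11H-dibenzo[b,e][1,4]dioxepine-4-carbaldehyde | Cc1cc(OC)c(C=O)c2c1C(=O)Oc1c(C)cc(OC)c(OC)c1O2 | intermediate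
21 | 3,6,7-trihydroxy-1,9-dimethyl-11-oxo-11H-dibenzo[b,e][1,4]dioxepine-4-carbaldehyde | Cc1cc(O)c(C=O)c2c1C(=O)Oc1c(C)cc(O)c(O)c1O2 | intermediate
22 | 3,3-dimethylacrylic acid | CC(C)=CC(=O)O | starting material
23 | 3,6,7-trihydroxy-1,9-dimethyl-8-(3-methylbut-2-enoyl)-11-oxo-11H-dibenzo[b,e][1,4]dioxepine-4-carbaldehyde (not isolated) | Cc1cc(O)c(C=O)c2c1C(=O)Oc1c(C)c(C(=O)C=C(C)C)c(O)c(O)c1O2 | intermediate
24 | CNP0271978.0 | Cc1cc(O)c(C=O)c2c1C(=O)Oc1c(C)c3c(c(O)c1O2)OC(C)(C)CC3=O | target

## Step count and least certain steps

Total: 14 steps. Longest linear sequence: 13 steps (1 to 24 through steps 1–6 and 8–14); the pyrone branch is one step (step 7).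

**Step 8 (key step).** The bromine on pyrone C3 and the di-ortho-substituted aryloxy group sit at the two carbons that must bond first, so the cycloaddition may be slow. At the temperature then needed, the push–pull alkyne may be lost by hydration or oligomerisation before it is trapped. Fallback: the bromine is taken off the diene and the formyl group is introduced last. The fallback sets out from 11 and the unbrominated pyrone 12, the parent case of this reaction type. Heating should give, through the bridged lactone F1 and loss of carbon dioxide, methyl 2-[2,3-dimethoxy-6-(methoxymethoxy)-5-methylphenoxy]-4-methoxy-6-methylbenzoate F2. Saponification as in step 9 gives the acid F3, acetal hydrolysis as in step 11 gives the hydroxy acid F4, and (CF3CO)2O closes ring C to the formyl-free depsidone trimethyl ether F5. BBr3 gives the triol F6, and 22 in P2O5/MeSO3H should acylate C8 to the enone F7, which closes ring D to the formyl-free analogue F8 of the target. Rieche formylation (Cl2CHOMe, TiCl4, CH2Cl2) is then expected at C4, between the C3 hydroxyl and O5, as orsellinates are formylated between their two oxygen substituents. This gives 24, where the fallback rejoins the route. The price is that C4 against C2, and ring B against the now formyl-free ring A in the annulation, are decided by electronics instead of by a bromine set beforehand.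

**Step 14.** In hot strong acid the unsaturated acid can alkylate the arene through its β-carbon instead of acylating it, which would lead to a dihydrocoumarin. The aldehyde can also condense with the electron-rich ring B of a second molecule, and the lactone can suffer transacylation. Fallback: acylation is done before the phenols are freed. The fallback sets out from 20: Friedel–Crafts acylation with 3-methylbut-2-enoyl chloride and AlCl3 in CH2Cl2 should give 3,6,7-trimethoxy-1,9-dimethyl-8-(3-methylbut-2-enoyl)-11-oxo-11H-dibenzo[b,e][1,4]dioxepine-4-carbaldehyde F9. In F9 every methoxy group is either ortho to a carbonyl group or flanked by two oxygens, so the milder BCl3 should cleave all three and give the triol enone 23. NaOAc in ethanol then closes ring D to 24. This detour also avoids BBr3 on 20.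

**Step 4.** The peracid may attack the dichlorovinyl ether, or the enol ether may be cleaved during methanolysis of the formate, because the vinyl ether is used here as a protecting group under oxidising conditions. Fallback: an ordinary protecting group carries the O5 oxygen through the oxidation and the vinyl ether is put on afterwards. The fallback sets out from 3. Benzylation (BnBr, K2CO3, DMF) gives 2-(benzyloxy)-3,4-dimethoxy-6-methylbenzaldehyde F10. mCPBA gives the formate F11, which K2CO3 in methanol converts into 2-(benzyloxy)-3,4-dimethoxy-6-methylphenol F12. MOMCl and iPr2NEt give the acetal F13, and hydrogenolysis (H2, Pd/C, EtOAc) frees 2,3-dimethoxy-6-(methoxymethoxy)-5-methylphenol F14. Reaction of F14 with 4 and K2CO3 in DMF, as in step 3, gives 8, where the fallback rejoins the route at the cost of two more steps.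

**Step 10.** The aryllithium 17 may be protonated, by traces of moisture or by the benzylic methyl group next to the carboxylate, or be alkylated by the 1-bromobutane formed in the exchange; either would give material without the formyl group. Fallback: the carbon is brought in by cross-coupling and unmasked by oxidative cleavage. The fallback sets out from 16. Suzuki–Miyaura coupling with K[CH2=CHBF3] (Pd(OAc)2, SPhos, K2CO3, THF/H2O, 80 °C) should give 2-[2,3-dimethoxy-6-(methoxymethoxy)-5-methylphenoxy]-3-ethenyl-4-methoxy-6-methylbenzoic acid F15. Lemieux–Johnson cleavage (catalytic OsO4, NaIO4, 2,6-lutidine, dioxane/H2O) then passes through the diol F16 and gives 18, where the fallback rejoins the route.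

## Further compounds

F1 | step 8 | methyl 5-[2,3-dimethoxy-6-(methoxymethoxy)-5-methylphenoxy]-8-methoxy-1-methyl-3-oxo-2-oxabicyclo[2.2.2]octa-5,7-diene-6-carboxylate (racemic, one enantiomer drawn, not isolated) | C[C@]12OC(=O)[C@H](C(OC)=C1)C(Oc3c(OC)c(OC)cc(C)c3OCOC)=C2C(=O)OC
F2 | step 8 | methyl 2-[2,3-dimethoxy-6-(methoxymethoxy)-5-methylphenoxy]-4-methoxy-6-methylbenzoate | COC(=O)c1c(C)cc(OC)cc1Oc1c(OC)c(OC)cc(C)c1OCOC
F3 | step 8 | 2-[2,3-dimethoxy-6-(methoxymethoxy)-5-methylphenoxy]-4-methoxy-6-methylbenzoic acid | OC(=O)c1c(C)cc(OC)cc1Oc1c(OC)c(OC)cc(C)c1OCOC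
F4 | step 8 | 2-(6-hydroxy-2,3-dimethoxy-5-methylphenoxy)-4-methoxy-6-methylbenzoic acid | OC(=O)c1c(C)cc(OC)cc1Oc1c(OC)c(OC)cc(C)c1O
F5 | step 8 | 3,6,7-trimethoxy-1,9-dimethyl-11H-dibenzo[b,e][1,4]dioxepin-11-one | Cc1cc(OC)cc2c1C(=O)Oc1c(C)cc(OC)c(OC)c1O2
F6 | step 8 | 3,6,7-trihydroxy-1,9-dimethyl-11H-dibenzo[b,e][1,4]dioxepin-11-one | Cc1cc(O)cc2c1C(=O)Oc1c(C)cc(O)c(O)c1O2
F7 | step 8 | 3,6,7-trihydroxy-1,9-dimethyl-8-(3-methylbut-2-enoyl)-11H-dibenzo[b,e][1,4]dioxepin-11-one (not isolated) | Cc1cc(O)cc2c1C(=O)Oc1c(C)c(C(=O)C=C(C)C)c(O)c(O)c1O2
F8 | step 8 | formyl-free analogue of the target (24 with hydrogen at C4) | Cc1cc(O)cc2c1C(=O)Oc1c(C)c3c(c(O)c1O2)OC(C)(C)CC3=O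
F9 | step 14 | 3,6,7-trimethoxy-1,9-dimethyl-8-(3-methylbut-2-enoyl)-11-oxo-11H-dibenzo[b,e][1,4]dioxepine-4-carbaldehyde | Cc1cc(OC)c(C=O)c2c1C(=O)Oc1c(C)c(C(=O)C=C(C)C)c(OC)c(OC)c1O2
F10 | step 4 | 2-(benzyloxy)-3,4-dimethoxy-6-methylbenzaldehyde | Cc1cc(OC)c(OC)c(OCc2ccccc2)c1C=O
F11 | step 4 | 2-(benzyloxy)-3,4-dimethoxy-6-methylphenyl formate (not isolated) | Cc1cc(OC)c(OC)c(OCc2ccccc2)c1OC=O
F12 | step 4 | 2-(benzyloxy)-3,4-dimethoxy-6-methylphenol | Cc1cc(OC)c(OC)c(OCc2ccccc2)c1O
F13 | step 4 | 2-(benzyloxy)-3,4-dimethoxy-1-(methoxymethoxy)-6-methylbenzene | Cc1cc(OC)c(OC)c(OCc2ccccc2)c1OCOC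
F14 | step 4 | 2,3-dimethoxy-6-(methoxymethoxy)-5-methylphenol | Cc1cc(OC)c(OC)c(O)c1OCOC
F15 | step 10 | 2-[2,3-dimethoxy-6-(methoxymethoxy)-5-methylphenoxy]-3-ethenyl-4-methoxy-6-methylbenzoic acid | OC(=O)c1c(C)cc(OC)c(C=C)c1Oc1c(OC)c(OC)cc(C)c1OCOC
F16 | step 10 | 3-(1,2-dihydroxyethyl)-2-[2,3-dimethoxy-6-(methoxymethoxy)-5-methylphenoxy]-4-methoxy-6-methylbenzoic acid (racemic, not isolated) | OC(=O)c1c(C)cc(OC)c(C(O)CO)c1Oc1c(OC)c(OC)cc(C)c1OCOC
A1 | alternative 1 | 6-hydroxy-2-[(6-hydroxy-8-methoxy-2,2,5-trimethyl-4-oxochroman-7-yl)oxy]-3-iodo-4-methylbenzaldehyde | Cc1cc(O)c(C=O)c(Oc2c(O)c(C)c3c(c2OC)OC(C)(C)CC3=O)c1I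
A2 | alternative 1 | carbon monoxide | [C-]#[O+]
A3 | alternative 1 | C6 methyl ether of the target | Cc1cc(O)c(C=O)c2c1C(=O)Oc1c(C)c3c(c(OC)c1O2)OC(C)(C)CC3=O
A4 | alternative 2 | 3-bromo-6-[(dimethylamino)methyl]-2-methoxy-5-methylbenzene-1,4-diol | Cc1c(O)c(Br)c(OC)c(O)c1CN(C)C
A5 | alternative 2 | isobutene | CC(C)=C
A6 | alternative 2 | 3-bromo-4-hydroxy-2-methoxy-5-methyl-6-methylidenecyclohexa-2,4-dien-1-one | C=C1C(=O)C(OC)=C(Br)C(O)=C1C
A7 | alternative 2 | 7-bromo-6-hydroxy-8-methoxy-2,2,5-trimethylchroman | Cc1c(O)c(Br)c(OC)c2c1CCC(C)(C)O2
A8 | alternative 3 | 2-{[(1Z)-2-bromo-3-(tert-butyldimethylsilyloxy)buta-1,3-dien-1-yl]oxy}-3,4-dimethoxy-6-methylphenyl but-2-ynoate | CC#CC(=O)Oc1c(C)cc(OC)c(OC)c1O/C=C(\Br)C(=C)O[Si](C)(C)C(C)(C)C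
A9 | alternative 3 | racemic cyclohexa-1,4-diene fused to the seven-membered lactone | CC1=C2C(=O)Oc3c(C)cc(OC)c(OC)c3OC2C(Br)=C(O[Si](C)(C)C(C)(C)C)C1
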